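**Retrosynthetic overview**
- The CH2 bridge is cut last, into the 6-(dimethylaminomethyl)chromene 8 (an ortho-quinone methide precursor) and propanoylfilicinic acid 9; both halves come from 1-(2,4,6-trihydroxyphenyl)propan-1-one 1.
- The pyran ring of the chromene half is closed on the finished benzene ring by joining C2 to C3 in a redox-neutral hydride-transfer cyclization of an ortho-ethynyl aryl isopropyl ether. In one isomerization the isopropyl CH becomes the quaternary C2 and the C≡CH unit becomes C4=C3.
- Enabling feature: the ring oxygen O1 sits on C8a between C8 (propanoyl) and C4a (alkynyl), so the tertiary α-oxy C–H of its isopropyl group is pressed onto the internal alkyne carbon C4 in a 1,5 relationship. C2 is a tertiary oxocarbenium carbon, and CMe2–CH=CH has the same oxidation level as CHMe2 plus C≡CH.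
- The alkyne comes from an aldehyde placed by Vilsmeier formylation of symmetric 1; the filicinic ring comes from dearomatizing gem-dimethylation of 1.
- Ring order: benzene ring (bought), pyran ring (step 5), dienone ring (step 8), union of the halves (step 9).

Key step: step 5

Remark: the target has no stereocentre and its only ring double bonds are fixed by the rings; the β-triketone and acylphloroglucinol units are written as the tautomers of the target structure.

**Route**

Step 1
Reactants: 1 1-(2,4,6-trihydroxyphenyl)propan-1-one
Product: 2 2,4,6-trihydroxy-3-propanoylbenzaldehyde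
Conditions: POCl3 (1.2 equiv), DMF (1.5 equiv), EtOAc, 0 °C to rt; then H2O, 50 °C
Reagents that add atoms: N,N-dimethylformamide, CN(C)C=O; water, O
Why: Vilsmeier–Haack formylation of the electron-rich acylphloroglucinol, in which the two free ring positions are equivalent and the new formyl group should deactivate the ring against a second formylation.

Step 2
Reactants: 2 2,4,6-trihydroxy-3-propanoylbenzaldehyde
Product: 3 4-formyl-5-hydroxy-6-propanoyl-1,3-phenylene bis(4-methylbenzenesulfonate)
Conditions: TsCl (2.05 equiv), Et3N (2.5 equiv), CH2Cl2, −20 °C to 0 °C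
Reagents that add atoms: 4-methylbenzenesulfonyl chloride, Cc1ccc(cc1)S(=O)(=O)Cl
Why: O-sulfonylation of phenols, in which the hydroxyl between the formyl and propanoyl groups is hydrogen-bonded on either side and doubly ortho-substituted, so the two other hydroxyls should react first.

Step 3
Reactants: 3 4-formyl-5-hydroxy-6-propanoyl-1,3-phenylene bis(4-methylbenzenesulfonate)
Product: 4 4-formyl-5-(propan-2-yloxy)-6-propanoyl-1,3-phenylene bis(4-methylbenzenesulfonate)
Conditions: 2-iodopropane (3 equiv), Cs2CO3 (1.5 equiv), DMF, 50 °C
Reagents that add atoms: 2-iodopropane, CC(C)I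
Why: Williamson ether synthesis on the only remaining, acidic phenol, whose caesium phenoxide should be alkylated on oxygen while the aryl sulfonates are inert to carbonate in dry DMF.

Step 4
Reactants: 4 4-formyl-5-(propan-2-yloxy)-6-propanoyl-1,3-phenylene bis(4-methylbenzenesulfonate)
Product: 5 4-ethynyl-5-(propan-2-yloxy)-6-propanoyl-1,3-phenylene bis(4-methylbenzenesulfonate)
Conditions: dimethyl (1-diazo-2-oxopropyl)phosphonate (1.5 equiv), K2CO3 (2 equiv), MeOH/THF, 0 °C to rt
Reagents that add atoms: dimethyl (1-diazo-2-oxopropyl)phosphonate, CC(=O)C(=[N+]=[N-])P(=O)(OC)OC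
Why: Seyferth–Gilbert homologation in its Ohira–Bestmann form, which converts aldehydes but not aryl ketones into terminal alkynes under mild carbonate conditions that the sulfonates should tolerate at low temperature.

Step 5
Reactants: 5 4-ethynyl-5-(propan-2-yloxy)-6-propanoyl-1,3-phenylene bis(4-methylbenzenesulfonate)
Product: 6 2,2-dimethyl-8-propanoyl-2H-chromene-5,7-diyl bis(4-methylbenzenesulfonate)
Conditions: PtI4 (10 mol %), MeCN, 4 Å molecular sieves, 100 °C, sealed tube
Reagents that add atoms: none
Why: Proposed new method: PtI4 should bind the terminal alkyne of 5 and make its internal carbon (later C4) electrophilic, the tertiary C–H of the isopropyl ether should deliver hydride to that carbon through a six-membered transition state (1,5-hydride shift), and the metal-bearing carbon of the resulting alkenylplatinum species (later C3) should then attack the O-aryl oxocarbenium carbon (later C2) with release of the catalyst. The closest known reaction types are the PtI4- or cationic-gold-catalysed hydride-transfer cyclization (hydroalkylation) of terminal alkynes held three atoms away from an ether α-C–H bond and the Lewis-acid-catalysed 1,5-hydride shift/cyclization of ortho-alkoxybenzylidene malonates to chromans; new is the aryl isopropyl ether as hydride donor combined with an arene tether and an unactivated alkyne. The pyran ring closes in a 6-endo mode with respect to the former alkyne (both of its carbons end up in the ring), the oxocarbenium C=O bond being endocyclic as well, and the C3=C4 double bond and the quaternary carbon C2 arise in the same event without change of oxidation level. No stereocentre is formed, and the ring enforces the cis double bond. The step needs hydride transfer to win over 5-endo attack of an ether oxygen on the bound alkyne and six- over five-membered closure: the flanking propanoyl and ethynyl groups force the O–CH bond out of the ring plane and over the alkyne, the isopropyl group is a poor migrating group so that oxonium formation at its oxygen should be reversible, the tosylate on the other neighbouring oxygen has neither a hydridic C–H nor nucleophilicity, and anti delivery of hydride places platinum cis to the arene so that ipso substitution at C3 leads to the unstrained six-membered ring.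

Step 6
Reactants: 6 2,2-dimethyl-8-propanoyl-2H-chromene-5,7-diyl bis(4-methylbenzenesulfonate)
Product: 7 1-(5,7-dihydroxy-2,2-dimethyl-2H-chromen-8-yl)propan-1-one
Conditions: KOH (6 equiv), MeOH/THF/H2O, 50 °C, argon; then 1 M HCl
Reagents that add atoms: none
Why: base hydrolysis of aryl sulfonates by attack at sulfur, which should be easy here because the leaving phenoxides are conjugated with the ketone, while the chromene is stable to base.

Step 7
Reactants: 7 1-(5,7-dihydroxy-2,2-dimethyl-2H-chromen-8-yl)propan-1-one
Product: 8 1-{6-[(dimethylamino)methyl]-5,7-dihydroxy-2,2-dimethyl-2H-chromen-8-yl}propan-1-one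
Conditions: CH2(NMe2)2 (1.1 equiv), 1,4-dioxane, rt
Reagents that add atoms: N,N,N',N'-tetramethylmethanediamine, CN(C)CN(C)C
Why: phenolic Mannich aminomethylation, in which the acidic phenol itself opens the aminal to the iminium ion and C6, between the two hydroxyls, is the only free and the most nucleophilic ring position.

Step 8
Reactants: 1 1-(2,4,6-trihydroxyphenyl)propan-1-one
Product: 9 3,5-dihydroxy-4,4-dimethyl-2-propanoylcyclohexa-2,5-dien-1-one
Conditions: NaOMe (4 equiv), MeI (2.2 equiv), MeOH, 0 °C to rt; then 1 M HCl
Reagents that add atoms: iodomethane, CI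
Why: dearomatizing double C-methylation of the acylphloroglucinol polyanion at one ring carbon, the established entry to acylfilicinic acids, in which the second methylation at the same carbon should be favoured because it gives the conjugated β-triketone.

Step 9
Reactants: 8 1-{6-[(dimethylamino)methyl]-5,7-dihydroxy-2,2-dimethyl-2H-chromen-8-yl}propan-1-one; 9 3,5-dihydroxy-4,4-dimethyl-2-propanoylcyclohexa-2,5-dien-1-one
Product: 11 6-[(5,7-dihydroxy-2,2-dimethyl-8-propanoyl-2H-chromen-6-yl)methyl]-3,5-dihydroxy-4,4-dimethyl-2-propanoylcyclohexa-2,5-dien-1-one, via ortho-quinone methide 10 (not isolated)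
Conditions: 1,4-dioxane, 90 °C, argon
Reagents that add atoms: none
Why: thermal loss of dimethylamine from the phenolic Mannich base should give the ortho-quinone methide, which is trapped at its exocyclic carbon by the enol carbon C6 of the vinylogous acid 9 (Michael addition, then rearomatization), so that only the mixed dimer can form from these two partners.

**Compound list**
1 | 1-(2,4,6-trihydroxyphenyl)propan-1-one (flopropione) | CCC(=O)c1c(O)cc(O)cc1O | starting material
2 | 2,4,6-trihydroxy-3-propanoylbenzaldehyde | CCC(=O)c1c(O)c(C=O)c(O)cc1O | intermediate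
3 | 4-formyl-5-hydroxy-6-propanoyl-1,3-phenylene bis(4-methylbenzenesulfonate) | CCC(=O)c1c(O)c(C=O)c(OS(=O)(=O)c2ccc(C)cc2)cc1OS(=O)(=O)c3ccc(C)cc3 | intermediate
4 | 4-formyl-5-(propan-2-yloxy)-6-propanoyl-1,3-phenylene bis(4-methylbenzenesulfonate) | CCC(=O)c1c(OC(C)C)c(C=O)c(OS(=O)(=O)c2ccc(C)cc2)cc1OS(=O)(=O)c3ccc(C)cc3 | intermediate
5 | 4-ethynyl-5-(propan-2-yloxy)-6-propanoyl-1,3-phenylene bis(4-methylbenzenesulfonate) | CCC(=O)c1c(OC(C)C)c(C#C)c(OS(=O)(=O)c2ccc(C)cc2)cc1OS(=O)(=O)c3ccc(C)cc3 | intermediate
6 | 2,2-dimethyl-8-propanoyl-2H-chromene-5,7-diyl bis(4-methylbenzenesulfonate) | CCC(=O)c1c(OS(=O)(=O)c2ccc(C)cc2)cc(OS(=O)(=O)c3ccc(C)cc3)c4c1OC(C)(C)C=C4 | intermediate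
7 | 1-(5,7-dihydroxy-2,2-dimethyl-2H-chromen-8-yl)propan-1-one | CCC(=O)c1c(O)cc(O)c2c1OC(C)(C)C=C2 | intermediate
8 | 1-{6-[(dimethylamino)methyl]-5,7-dihydroxy-2,2-dimethyl-2H-chromen-8-yl}propan-1-one | CCC(=O)c1c(O)c(CN(C)C)c(O)c2c1OC(C)(C)C=C2 | intermediate
9 | 3,5-dihydroxy-4,4-dimethyl-2-propanoylcyclohexa-2,5-dien-1-one (propanoylfilicinic acid) | CCC(=O)C1=C(O)C(C)(C)C(O)=CC1=O | intermediate
10 | 5-hydroxy-2,2-dimethyl-6-methylidene-8-propanoyl-2H-chromen-7(6H)-one (ortho-quinone methide, not isolated) | C=C1C(=O)C(C(=O)CC)=C2OC(C)(C)C=CC2=C1O | intermediate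
11 | 6-[(5,7-dihydroxy-2,2-dimethyl-8-propanoyl-2H-chromen-6-yl)methyl]-3,5-dihydroxy-4,4-dimethyl-2-propanoylcyclohexa-2,5-dien-1-one | CCC(=O)C1=C(O)C(C)(C)C(O)=C(Cc2c(O)c3c(c(C(=O)CC)c2O)OC(C)(C)C=C3)C1=O | target

**Count**
Total steps: 9. Longest linear sequence: 8 steps (steps 1 to 7, then step 9); step 8 is a one-step side branch from 1.

**Steps most likely to fail**

Step 5 (proposed new method). The ether oxygen may add 5-endo to the platinum-bound alkyne with loss of the isopropyl group, closure may occur through the other alkenyl carbon to a five-membered ring, the alkyne may be hydrated, or hydride transfer may not start because the electron-poor aryl ether is a weak donor. The fallback uses known chemistry, sets out from 1 and comes back to the route at 7. Compound 1 would be protected with MOMCl and iPr2NEt in CH2Cl2, where the chelated hydroxyl stays free, to give 1-[2-hydroxy-4,6-bis(methoxymethoxy)phenyl]propan-1-one F1. Condensation of F1 with 3-methylbut-2-enal under ethylenediammonium diacetate in refluxing toluene (Knoevenagel-type condensation at the one free ortho carbon, then oxa-6π electrocyclization, which closes the pyran ring at the O1–C2 bond) should give 1-[5,7-bis(methoxymethoxy)-2,2-dimethyl-2H-chromen-8-yl]propan-1-one F2. HCl in MeOH at 40 °C would remove both acetals and give 7.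

Step 2. Sulfonylation may also take place at the hydroxyl between the two carbonyl groups, or run on to the trisulfonate, which would later put the isopropyl group on the wrong oxygen. The fallback sets out from 1 and comes back at 4; it fixes the regiochemistry by a phenol-directed formylation instead of a selective sulfonylation. Compound 1 would be converted with MOMCl and iPr2NEt into 1-[2-hydroxy-4,6-bis(methoxymethoxy)phenyl]propan-1-one F1. Casnati–Skattebøl ortho-formylation (MgCl2, Et3N, paraformaldehyde, MeCN, reflux) at the only carbon ortho to the free hydroxyl should give 2-hydroxy-4,6-bis(methoxymethoxy)-3-propanoylbenzaldehyde F3. Alkylation with 2-iodopropane and Cs2CO3 in DMF would give 4,6-bis(methoxymethoxy)-2-(propan-2-yloxy)-3-propanoylbenzaldehyde F4. HCl in MeOH would give 4,6-dihydroxy-2-(propan-2-yloxy)-3-propanoylbenzaldehyde F5, and TsCl with Et3N in CH2Cl2 would sulfonylate both remaining hydroxyls to give 4.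

Step 9. The quinone methide may add to a second molecule of the phenol, and the liberated amine may promote exchange of the halves of the methylene-bridged product, so that symmetrical dimers form. The fallback sets out from 7 and 9, bypasses 8 and arrives at 11. Equimolar 7 and 9 would be treated with paraformaldehyde and NaH in THF at 0 °C to rt, the classical three-component route to methylene-bridged acylphloroglucinol dimers: hydroxymethylation of the filicinic enolate, elimination to the exocyclic enone, Michael addition of the phloroglucinol anion. The symmetrical dimers would be removed by chromatography.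

**Further compounds**
F1 | step 5 | 1-[2-hydroxy-4,6-bis(methoxymethoxy)phenyl]propan-1-one | CCC(=O)c1c(O)cc(OCOC)cc1OCOC
F2 | step 5 | 1-[5,7-bis(methoxymethoxy)-2,2-dimethyl-2H-chromen-8-yl]propan-1-one | CCC(=O)c1c(OCOC)cc(OCOC)c2c1OC(C)(C)C=C2
F3 | step 2 | 2-hydroxy-4,6-bis(methoxymethoxy)-3-propanoylbenzaldehyde | CCC(=O)c1c(O)c(C=O)c(OCOC)cc1OCOC
F4 | step 2 | 4,6-bis(methoxymethoxy)-2-(propan-2-yloxy)-3-propanoylbenzaldehyde | CCC(=O)c1c(OC(C)C)c(C=O)c(OCOC)cc1OCOC
F5 | step 2 | 4,6-dihydroxy-2-(propan-2-yloxy)-3-propanoylbenzaldehyde | CCC(=O)c1c(OC(C)C)c(C=O)c(O)cc1O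
F0 | step 9 | none | none
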